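The earlier runs and the new flask stem from a simulated flask for substances that don't exist.

Theta, beta, zeta and gamma get the same amounts: Ptn at 1.50 of the Sub charge, and that ratio, Ptn charged per Sub charged, is what I call the budget.

| flask | Sub | Ptn | remark | time |
|---|---|---|---|---|
| west | 0.25 M | 0.375 M | run made earlier |  |
| south | 0.35 M | 0.375 M | run made earlier |  |
| north-west | 0.55 M | 0.375 M | run made earlier |  |
| east | 0.25 M | 0.19 M | run made earlier |  |
| theta | 0.25 M | 0.375 M | a closed flask charged with all of it at once and left for 6.0 d | 6.0 d |
| beta | 0.25 M | 0.375 M | one stirred flow tank at steady state, fed with the mixture as stated, mean residence time 6.0 d |  |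
| zeta | 0.25 M | 0.375 M | one stirred flow tank at steady state, fed with the mixture as stated, mean residence time 60.0 d |  |
| gamma | 0.25 M (fed, over 3.00 d) | 0.375 M | a stirred flask in which Sub is dosed at a steady rate over 3.00 d without added volume, worked up at 6.0 d | 6.0 d |

| run | time / d | Imd2 / % |
|---|---|---|
| west | 0.500 | 18.6 |
| west | 1.67 | 25.1 |
| west | 3.00 | 23.1 |
| west | 4.00 | 23.0 |
| west | 6.00 | 23.3 |
| south | 0.625 | 18.4 |
| south | 1.25 | 22.2 |
| south | 2.00 | 21.2 |
| south | 3.00 | 23.9 |
| south | 4.00 | 20.1 |
| north-west | 0.333 | 10.9 |
| north-west | 0.833 | 14.3 |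
| north-west | 1.67 | 15.2 |
| north-west | 2.50 | 16.4 |
| north-west | 4.00 | 15.0 |
| east | 0.333 | 7.0 |
| east | 0.833 | 11.3 |
| east | 1.67 | 17.6 |
| east | 2.50 | 16.3 |
| east | 4.00 | 17.5 |

(scatter of a reading: 1 percentage point)

- the set-up with the highest amount of Imd2 at the outlet or at the end, in percent of the Sub put in ("none" if the first two lie within 2 percentage points) (theta / beta / zeta / gamma / none)
- amount of Imd2 at the outlet or at the end, in percent of the Sub put in, theta
- amount of Imd2 at the outlet or at the end, in percent of the Sub put in, beta
- amount of Imd2 at the outlet or at the end, in percent of the Sub put in, zeta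
- amount of Imd2 at the outlet or at the end, in percent of the Sub put in, gamma

- the stated concentrations are those of everything mixed, before any reaction; amounts are the same in each set-up
- the feed brings no volume worth counting
- the earlier runs were made in a closed, stirred flask

The west run is theta's charge in theta's kind of flask, and with the other times it makes a ladder. Imd2 stands at 18.6% after 0.500 d, and integrating a first-order approach to the last reading, 23.3%, gives a time constant of 0.312 d, a figure read from scattered readings, and this rise is the fastest rung. Slower than that rise comes the dosing in gamma, 3.00 d, then the 6.0 d of theta and of the beta tank, and last the 60.0 d of zeta. By 3.00 d the west run reads flat within the scatter of 1 percentage point, so I put theta at about 23.3%.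

Set beside the budget, the late readings stand thus: 0.682 in the north-west run gives 15.0%, 0.760 in the east run gives 17.5%, 1.07 in the south run gives 20.1% to 23.9%, and 1.50 in the west run gives 23.3%. No reading shows Ptn, and no run shows a tank or a dosed feed, so I reckon nothing of my own for beta, zeta or gamma.

The forecast names theta as best, with 23.5% in theta, 14.5% in beta, 14.5% in zeta and 13% in gamma. Its ground for the tanks is: “Back-mixed tanks favour over-reaction of an intermediate”. Its theta differs from my figure by 0.2 points.

The flask gives theta as best, with 23.9% in theta, 13.7% in beta, 13.4% in zeta and 15.0% in gamma, so gamma ends higher than either tank, where the forecast had it lower.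

    Sub + Ptn → Imd (k = 5.30 × 10⁻⁵ M⁻¹ s⁻¹)
    Ptn + Imd → Imd2 (k = 2.00 × 10⁻⁴ M⁻¹ s⁻¹)
    Ptn + Imd2 → Imd3 (k = 1.00 × 10⁻⁴ M⁻¹ s⁻¹)
    Ptn + Imd3 → Imd4 (k = 2.80 × 10⁻⁶ M⁻¹ s⁻¹)
    2 Ptn → Pdt (k = 1.90 × 10⁻⁶ M⁻¹ s⁻¹)

Theta at 6.00 d holds Ptn, the limiting reagent, at 0.0102% of its charge, and the adducts, each counted by the Ptn it carries, plus Pdt at two Ptn, add up to 1.50 against the budget of 1.50. A neighbour, theta with 1.0 M of Sub, has a budget of 0.375 equiv: the same count gives 0.375, and its Imd2, in percent of its own Sub charge, ends lower than gamma's, at 8.40%.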